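**Plan**

- Numbering: C7/C7′ are the benzylic CH2 groups, C8/C8′ the methines, C9/C9′ the CH2OAc carbons; ring A is 3,4-dimethoxyphenyl, ring B is 4-hydroxy-3,5-dimethoxyphenyl.
- Retrosynthesis: after the phenol benzyl group is removed, the ring A–C7 and ring B–C7′ bonds are cut, each back to a carboxylic acid one carbon longer (decarboxylative arylation). The two acid carbons are rejoined as the C=C of a cyclohexene (ozonolysis). C7–C8 and C8′–C7′ are then cut by a retro-[4+2] to buta-1,3-diene and a fumaric half-ester imide.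
- Enabling feature: the chain C7–C8–C8′–C7′, with C9 and C9′ on its methines, is the C3–C2–C1–C6 edge of a trans-cyclohex-4-ene-1,2-dicarboxylate (C9/C9′ are the carboxyl carbons). The alkene carbons C4/C5 of that ring are expendable and are replaced by ring A and ring B.
- Forward order: imide, then the asymmetric Diels–Alder ring (the only ring built, opened again later), reduction and acetylation, ozonolysis with end differentiation, ring A on the first terminus, ring B on the second, debenzylation.
- Stereochemistry: both centres (8R,8′R) are set in the cycloaddition, trans from the E-dienophile and absolute from the chiral titanium catalyst. They are never α to a carbonyl afterwards.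

Key step: step 2

Assumption: the (R,R)-TADDOL-derived dichlorotitanium diolate is taken to deliver the diene to the Cα-Re face of imide 5, the face that leads to the (1R,2R) adduct. The sense is to be confirmed at diol 8 against the known sign of rotation, and the enantiomeric ligand (equally available) is used if the opposite sense is found.

**Route**

Step 1
Reactants: 1 monomethyl fumarate; 2 oxazolidin-2-one
Product: 5 methyl (E)-4-oxo-4-(2-oxo-1,3-oxazolidin-3-yl)but-2-enoate, via acid chloride 3 (not isolated), via lithium oxazolidinide 4 (not isolated)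
Conditions: 1, (COCl)2, DMF (cat.), CH2Cl2, 0 °C → rt, evaporate; 2, n-BuLi, THF, −78 °C; then crude 3, −78 → 0 °C
Reagents that add atoms: none
Why: Acid chloride formation followed by N-acylation of the lithiated carbamate nitrogen (nucleophilic acyl substitution) is the standard entry to 3-enoyl-oxazolidin-2-ones, and the low temperature should keep the nitrogen nucleophile from conjugate addition, leaving the E double bond intact.

Step 2
Reactants: 5 methyl (E)-4-oxo-4-(2-oxo-1,3-oxazolidin-3-yl)but-2-enoate; 6 buta-1,3-diene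
Product: 7 methyl (1R,2R)-2-[(2-oxo-1,3-oxazolidin-3-yl)carbonyl]cyclohex-4-ene-1-carboxylate
Conditions: TiCl2(OiPr)2 (10 mol%), (4R,5R)-2,2-dimethyl-α,α,α′,α′-tetraphenyl-1,3-dioxolane-4,5-dimethanol [(R,R)-TADDOL, 11 mol%], 4 Å molecular sieves, toluene/petroleum ether, 0 °C → rt, excess 6, sealed vessel
Reagents that add atoms: none
Why: Ligand exchange of TiCl2(OiPr)2 with the diol should give a dichlorotitanium diolate (tetravalent titanium) that binds 5 through both imide carbonyl oxygens, locking the enoyl unit s-cis and lowering its LUMO while the ester carbonyl stays a spectator. s-cis Butadiene then adds across the fumaroyl C=C in a concerted suprafacial [4+2] cycloaddition, so the two new C–C bonds (the later C7–C8 and C8′–C7′) and the cyclohexene ring are formed together in one intermolecular cycloaddition. The closest known reaction type is the chiral titanium–TADDOLate-catalysed Diels–Alder reaction of 3-(alk-2-enoyl)oxazolidin-2-ones with simple dienes. The trans relation of the two new stereocentres follows stereospecifically from the E geometry of 5, and their absolute configuration from the aryl groups of the (R,R)-diolate, which are expected to cover the Cα-Si face so that the diene adds to the Cα-Re face. Because butadiene is unsubstituted there is no regiochemical or endo/exo question, so enantioface selection is the only selectivity needed, and the rigid two-point binding of the imide to the chiral Lewis acid is what should secure it.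

Step 3
Reactants: 7 methyl (1R,2R)-2-[(2-oxo-1,3-oxazolidin-3-yl)carbonyl]cyclohex-4-ene-1-carboxylate
Product: 8 [(1R,2R)-cyclohex-4-ene-1,2-diyl]dimethanol
Conditions: LiAlH4, THF, 0 °C → rt; H2O/aq. NaOH work-up
Reagents that add atoms: none
Why: Hydride reduction with LiAlH4 should take the methyl ester and the exocyclic imide carbonyl to primary alcohols with release of oxazolidin-2-one, leave the isolated alkene alone, and outpace any enolisation of the already preferred trans centres.

Step 4
Reactants: 8 [(1R,2R)-cyclohex-4-ene-1,2-diyl]dimethanol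
Product: 9 [(1R,2R)-cyclohex-4-ene-1,2-diyl]bis(methylene) diacetate
Conditions: Ac2O, pyridine, DMAP (cat.), CH2Cl2, rt
Reagents that add atoms: acetic anhydride, CC(=O)OC(C)=O
Why: DMAP-catalysed O-acylation of two unhindered primary alcohols installs the acetates of the target at once, where they also serve as protecting groups for the rest of the route.

Step 5
Reactants: 9 [(1R,2R)-cyclohex-4-ene-1,2-diyl]bis(methylene) diacetate
Product: 12 [(2R,3R)-2-(2,2-dimethoxyethyl)-3-(2-oxoethyl)butane-1,4-diyl] diacetate, via methoxy hydroperoxide aldehyde 10 (not isolated), via methoxy hydroperoxide acetal 11 (not isolated)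
Conditions: O3, CH2Cl2/MeOH (5:1), −78 °C; TsOH·H2O (cat.), −78 °C → rt; NaHCO3; Me2S, rt
Reagents that add atoms: ozone, [O-][O+]=O; methanol, CO
Why: Ozonolysis in methanol (Criegee cleavage with solvent trapping of the carbonyl oxide) gives an aldehyde and an α-methoxy hydroperoxide, acid then acetalises only the free aldehyde and Me2S reduces the hydroperoxide end to the second aldehyde; since the two alkene carbons of C2-symmetric 9 are homotopic a single aldehyde-acetal should result, and brief exposure to catalytic acid should not transesterify the primary acetates.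

Step 6
Reactants: 12 [(2R,3R)-2-(2,2-dimethoxyethyl)-3-(2-oxoethyl)butane-1,4-diyl] diacetate
Product: 13 (3R,4R)-3,4-bis(acetoxymethyl)-6,6-dimethoxyhexanoic acid
Conditions: NaClO2, NaH2PO4, 2-methyl-2-butene, t-BuOH/H2O, 0 °C → rt
Reagents that add atoms: sodium chlorite, [Na+].[O-]Cl=O
Why: The Pinnick oxidation converts the aldehyde to the acid near pH 4, where acetates and the dimethyl acetal should hold, and the stereocentres are β to the carbonyl and cannot epimerise.

Step 7
Reactants: 13 (3R,4R)-3,4-bis(acetoxymethyl)-6,6-dimethoxyhexanoic acid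
Product: 14 1,3-dioxoisoindolin-2-yl (3R,4R)-3,4-bis(acetoxymethyl)-6,6-dimethoxyhexanoate
Conditions: N-hydroxyphthalimide, DIC, DMAP (cat.), CH2Cl2, rt
Reagents that add atoms: N-hydroxyphthalimide, O=C1c2ccccc2C(=O)N1O
Why: Carbodiimide-mediated (Steglich-type) esterification under neutral conditions gives the redox-active N-acyloxyphthalimide without touching the acetal or the acetates.

Step 8
Reactants: 14 1,3-dioxoisoindolin-2-yl (3R,4R)-3,4-bis(acetoxymethyl)-6,6-dimethoxyhexanoate; 15 4-bromo-1,2-dimethoxybenzene
Product: 18 [(2R,3R)-2-(3,4-dimethoxybenzyl)-3-(2,2-dimethoxyethyl)butane-1,4-diyl] diacetate, via arylmagnesium bromide 16 (not isolated), via arylzinc chloride 17 (not isolated)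
Conditions: 15, Mg, LiCl, THF, rt; ZnCl2, THF, 0 °C → rt; then 14, NiCl2·glyme (20 mol%), 4,4′-di-tert-butyl-2,2′-bipyridine (40 mol%), THF/DMF, rt
Reagents that add atoms: none
Why: In this nickel-catalysed decarboxylative Negishi-type arylation, single-electron reduction of the N-acyloxyphthalimide releases CO2 and a primary alkyl radical that is captured by the arylnickel species formed from 17, and reductive elimination forms the ring A–C7 bond; arylzinc reagents tolerate acetates and acetals, and the radical sits on a CH2 so the neighbouring stereocentre is untouched.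

Step 9
Reactants: 18 [(2R,3R)-2-(3,4-dimethoxybenzyl)-3-(2,2-dimethoxyethyl)butane-1,4-diyl] diacetate
Product: 19 [(2R,3R)-2-(3,4-dimethoxybenzyl)-3-(2-oxoethyl)butane-1,4-diyl] diacetate
Conditions: 1 M aq. HCl, THF, rt
Reagents that add atoms: water, O
Why: Acid-catalysed acetal hydrolysis in dilute aqueous acid at room temperature should spare the primary acetates and be too mild for cyclisation of the liberated aldehyde onto the dimethoxyarene.

Step 10
Reactants: 19 [(2R,3R)-2-(3,4-dimethoxybenzyl)-3-(2-oxoethyl)butane-1,4-diyl] diacetate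
Product: 20 (3R,4R)-3,4-bis(acetoxymethyl)-5-(3,4-dimethoxyphenyl)pentanoic acid
Conditions: NaClO2, NaH2PO4, 2-methyl-2-butene (large excess), t-BuOH/H2O, 0 °C → rt
Reagents that add atoms: sodium chlorite, [Na+].[O-]Cl=O
Why: Pinnick oxidation again, with the alkene scavenger in excess to intercept hypochlorous acid before it can chlorinate the electron-rich ring A.

Step 11
Reactants: 20 (3R,4R)-3,4-bis(acetoxymethyl)-5-(3,4-dimethoxyphenyl)pentanoic acid
Product: 21 1,3-dioxoisoindolin-2-yl (3R,4R)-3,4-bis(acetoxymethyl)-5-(3,4-dimethoxyphenyl)pentanoate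
Conditions: N-hydroxyphthalimide, DIC, DMAP (cat.), CH2Cl2, rt
Reagents that add atoms: N-hydroxyphthalimide, O=C1c2ccccc2C(=O)N1O
Why: The same Steglich-type esterification as in step 7 gives the second redox-active ester.

Step 12
Reactants: 22 4-bromo-2,6-dimethoxyphenol
Product: 23 2-(benzyloxy)-5-bromo-1,3-dimethoxybenzene
Conditions: BnBr, K2CO3, DMF, rt
Reagents that add atoms: benzyl bromide, BrCc1ccccc1
Why: Williamson etherification (SN2 of the phenoxide on benzyl bromide) masks the acidic phenol, which would otherwise quench the arylmagnesium and arylzinc reagents, as an ether that is removable by hydrogenolysis at the end.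

Step 13
Reactants: 21 1,3-dioxoisoindolin-2-yl (3R,4R)-3,4-bis(acetoxymethyl)-5-(3,4-dimethoxyphenyl)pentanoate; 23 2-(benzyloxy)-5-bromo-1,3-dimethoxybenzene
Product: 26 [(2R,3R)-2-[4-(benzyloxy)-3,5-dimethoxybenzyl]-3-(3,4-dimethoxybenzyl)butane-1,4-diyl] diacetate, via arylmagnesium bromide 24 (not isolated), via arylzinc chloride 25 (not isolated)
Conditions: 23, Mg, LiCl, THF, rt; ZnCl2, THF, 0 °C → rt; then 21, NiCl2·glyme (20 mol%), 4,4′-di-tert-butyl-2,2′-bipyridine (40 mol%), THF/DMF, rt
Reagents that add atoms: none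
Why: The same nickel-catalysed decarboxylative Negishi-type arylation as in step 8 forms the ring B–C7′ bond; capture of the primary radical by nickel should be much faster than its addition to ring A, and the zinc carbon of 25 has no ortho substituents.

Step 14
Reactants: 26 [(2R,3R)-2-[4-(benzyloxy)-3,5-dimethoxybenzyl]-3-(3,4-dimethoxybenzyl)butane-1,4-diyl] diacetate
Product: 27 Justin C [(2R,3R)-2-(3,4-dimethoxybenzyl)-3-(4-hydroxy-3,5-dimethoxybenzyl)butane-1,4-diyl] diacetate
Conditions: H2 (1 atm), 10% Pd/C, EtOAc, rt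
Reagents that add atoms: none
Why: Catalytic hydrogenolysis cleaves only the benzyl aryl ether; acetates, methyl ethers and the benzylic C–C bonds are inert under these neutral conditions.

**Compound list**

1 | monomethyl fumarate, (E)-4-methoxy-4-oxobut-2-enoic acid | COC(=O)/C=C/C(=O)O | starting material
2 | oxazolidin-2-one | O=C1NCCO1 | starting material
3 | methyl (E)-4-chloro-4-oxobut-2-enoate | COC(=O)/C=C/C(Cl)=O | intermediate
4 | lithium 2-oxo-1,3-oxazolidin-3-ide | [Li+].O=C1[N-]CCO1 | intermediate
5 | methyl (E)-4-oxo-4-(2-oxo-1,3-oxazolidin-3-yl)but-2-enoate | COC(=O)/C=C/C(=O)N1CCOC1=O | intermediate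
6 | buta-1,3-diene | C=CC=C | starting material
7 | methyl (1R,2R)-2-[(2-oxo-1,3-oxazolidin-3-yl)carbonyl]cyclohex-4-ene-1-carboxylate | C1[C@@H](C(=O)N2CCOC2=O)[C@H](C(=O)OC)CC=C1 | intermediate
8 | [(1R,2R)-cyclohex-4-ene-1,2-diyl]dimethanol | C1[C@@H](CO)[C@H](CO)CC=C1 | intermediate
9 | [(1R,2R)-cyclohex-4-ene-1,2-diyl]bis(methylene) diacetate | C1[C@@H](COC(C)=O)[C@H](COC(C)=O)CC=C1 | intermediate
10 | [(2R,3R)-2-(2-hydroperoxy-2-methoxyethyl)-3-(2-oxoethyl)butane-1,4-diyl] diacetate (epimers at the peroxy carbon) | O=CC[C@@H](COC(C)=O)[C@H](COC(C)=O)CC(OC)OO | intermediate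
11 | [(2R,3R)-2-(2,2-dimethoxyethyl)-3-(2-hydroperoxy-2-methoxyethyl)butane-1,4-diyl] diacetate (epimers at the peroxy carbon) | COC(OC)C[C@@H](COC(C)=O)[C@H](COC(C)=O)CC(OC)OO | intermediate
12 | [(2R,3R)-2-(2,2-dimethoxyethyl)-3-(2-oxoethyl)butane-1,4-diyl] diacetate | COC(OC)C[C@@H](COC(C)=O)[C@H](COC(C)=O)CC=O | intermediate
13 | (3R,4R)-3,4-bis(acetoxymethyl)-6,6-dimethoxyhexanoic acid | COC(OC)C[C@@H](COC(C)=O)[C@H](COC(C)=O)CC(=O)O | intermediate
14 | 1,3-dioxoisoindolin-2-yl (3R,4R)-3,4-bis(acetoxymethyl)-6,6-dimethoxyhexanoate | COC(OC)C[C@@H](COC(C)=O)[C@H](COC(C)=O)CC(=O)ON1C(=O)c2ccccc2C1=O | intermediate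
15 | 4-bromo-1,2-dimethoxybenzene | COc1ccc(Br)cc1OC | starting material
16 | (3,4-dimethoxyphenyl)magnesium bromide | COc1ccc([Mg]Br)cc1OC | intermediate
17 | (3,4-dimethoxyphenyl)zinc chloride | COc1ccc([Zn]Cl)cc1OC | intermediate
18 | [(2R,3R)-2-(3,4-dimethoxybenzyl)-3-(2,2-dimethoxyethyl)butane-1,4-diyl] diacetate | COc1ccc(C[C@@H](COC(C)=O)[C@H](COC(C)=O)CC(OC)OC)cc1OC | intermediate
19 | [(2R,3R)-2-(3,4-dimethoxybenzyl)-3-(2-oxoethyl)butane-1,4-diyl] diacetate | COc1ccc(C[C@@H](COC(C)=O)[C@H](COC(C)=O)CC=O)cc1OC | intermediate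
20 | (3R,4R)-3,4-bis(acetoxymethyl)-5-(3,4-dimethoxyphenyl)pentanoic acid | COc1ccc(C[C@@H](COC(C)=O)[C@H](COC(C)=O)CC(=O)O)cc1OC | intermediate
21 | 1,3-dioxoisoindolin-2-yl (3R,4R)-3,4-bis(acetoxymethyl)-5-(3,4-dimethoxyphenyl)pentanoate | COc1ccc(C[C@@H](COC(C)=O)[C@H](COC(C)=O)CC(=O)ON2C(=O)c3ccccc3C2=O)cc1OC | intermediate
22 | 4-bromo-2,6-dimethoxyphenol | COc1cc(Br)cc(OC)c1O | starting material
23 | 2-(benzyloxy)-5-bromo-1,3-dimethoxybenzene | COc1cc(Br)cc(OC)c1OCc1ccccc1 | intermediate
24 | [4-(benzyloxy)-3,5-dimethoxyphenyl]magnesium bromide | COc1cc([Mg]Br)cc(OC)c1OCc1ccccc1 | intermediate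
25 | [4-(benzyloxy)-3,5-dimethoxyphenyl]zinc chloride | COc1cc([Zn]Cl)cc(OC)c1OCc1ccccc1 | intermediate
26 | [(2R,3R)-2-[4-(benzyloxy)-3,5-dimethoxybenzyl]-3-(3,4-dimethoxybenzyl)butane-1,4-diyl] diacetate | COc1ccc(C[C@@H](COC(C)=O)[C@H](COC(C)=O)Cc2cc(OC)c(OCc3ccccc3)c(OC)c2)cc1OC | intermediate
27 | Justin C, [(2R,3R)-2-(3,4-dimethoxybenzyl)-3-(4-hydroxy-3,5-dimethoxybenzyl)butane-1,4-diyl] diacetate | COc1ccc(C[C@@H](COC(C)=O)[C@H](COC(C)=O)Cc2cc(OC)c(O)c(OC)c2)cc1OC | target

**Step count**

Total: 14 steps. Longest linear sequence: 13 steps (steps 1–11, 13 and 14, from monomethyl fumarate); step 12 is a one-step side branch.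

**Steps most likely to fail, with fallbacks**

1. Step 13. Attack of the arylzinc reagent on the activated ester carbonyl, or reduction, dimerisation or cyclisation onto ring A of the primary radical, may compete with its capture by nickel on this late, functionalised substrate. The fallback sets out from 21 and makes the same C–aryl bond by two-electron palladium catalysis. Decarboxylative borylation of 21 under blue light with bis(catecholato)diboron in N,N-dimethylacetamide should give the catechol boronate [(2R,3R)-2-[(1,3,2-benzodioxaborol-2-yl)methyl]-3-(3,4-dimethoxybenzyl)butane-1,4-diyl] diacetate F1. Pinacol and Et3N in the same flask convert it into the pinacol boronate [(2R,3R)-2-(3,4-dimethoxybenzyl)-3-[(4,4,5,5-tetramethyl-1,3,2-dioxaborolan-2-yl)methyl]butane-1,4-diyl] diacetate F2. KHF2 in MeOH/H2O then gives potassium [(2R,3R)-4-acetoxy-2-(acetoxymethyl)-3-(3,4-dimethoxybenzyl)butyl]trifluoroborate F3. Suzuki–Miyaura coupling of this primary alkyltrifluoroborate with bromide 23 (Pd(OAc)2, 2-dicyclohexylphosphino-2′,6′-diisopropoxybiphenyl, K2CO3, toluene/H2O, 80 °C) comes back to the route at 26. Any acetate lost to aqueous carbonate would be restored with Ac2O/pyridine, since the phenol is still benzylated at that stage.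

2. Step 8. The same competition between acyl attack, radical reduction and nickel capture applies to the first arylation, and zinc salts could also erode the acetal. The fallback sets out from acid 13 and reverses the polarity of the partners. Iododecarboxylation of 13 (PhI(OAc)2, I2, visible light, cyclohexane/CH2Cl2, reflux) should give the primary iodide [(2R,3R)-2-(2,2-dimethoxyethyl)-3-(iodomethyl)butane-1,4-diyl] diacetate F4. Zinc insertion (Zn dust, LiCl, THF, rt → 40 °C) converts it into {(2R,3R)-4-acetoxy-2-(acetoxymethyl)-3-(2,2-dimethoxyethyl)butyl}zinc iodide F5, an ester-tolerant alkylzinc reagent. Negishi coupling of this reagent with bromide 15 (Pd(OAc)2, 2-dicyclohexylphosphino-2′,6′-dimethoxybiphenyl, THF, rt → 50 °C; zerovalent palladium formed in the flask) comes back to the route at 18.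

3. Step 2. Enantioface discrimination may be incomplete, or the cycloaddition of the weakly reactive gaseous diene may stall through catalyst deactivation by traces of water. The fallback sets out from the acid chloride 3 and replaces catalyst control by a covalently bound auxiliary. Commercial (4R)-4-benzyl-1,3-oxazolidin-2-one is deprotonated with n-BuLi (THF, −78 °C) to lithium (4R)-4-benzyl-2-oxo-1,3-oxazolidin-3-ide F6, which is acylated by 3 to give methyl (E)-4-[(4R)-4-benzyl-2-oxo-1,3-oxazolidin-3-yl]-4-oxobut-2-enoate F7. Et2AlCl (1.4 equiv) and excess butadiene 6 in CH2Cl2 at −78 °C should give methyl (1R,2R)-2-{[(4R)-4-benzyl-2-oxo-1,3-oxazolidin-3-yl]carbonyl}cyclohex-4-ene-1-carboxylate F8. In the aluminium chelate the s-cis enoyl unit lies next to C4 of the auxiliary, the (R)-benzyl group covers the Cα-Si face and the diene adds to the Cα-Re face. The minor diastereomer would be removed by crystallisation or chromatography. LiAlH4 in THF then reduces imide and ester and comes back to the route at diol 8, with recovery of the auxiliary.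

Further compounds
F1 | step 13 | [(2R,3R)-2-[(1,3,2-benzodioxaborol-2-yl)methyl]-3-(3,4-dimethoxybenzyl)butane-1,4-diyl] diacetate | COc1ccc(C[C@@H](COC(C)=O)[C@H](COC(C)=O)CB2Oc3ccccc3O2)cc1OC
F2 | step 13 | [(2R,3R)-2-(3,4-dimethoxybenzyl)-3-[(4,4,5,5-tetramethyl-1,3,2-dioxaborolan-2-yl)methyl]butane-1,4-diyl] diacetate | COc1ccc(C[C@@H](COC(C)=O)[C@H](COC(C)=O)CB2OC(C)(C)C(C)(C)O2)cc1OC
F3 | step 13 | potassium [(2R,3R)-4-acetoxy-2-(acetoxymethyl)-3-(3,4-dimethoxybenzyl)butyl]trifluoroborate | [K+].COc1ccc(C[C@@H](COC(C)=O)[C@H](COC(C)=O)C[B-](F)(F)F)cc1OC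
F4 | step 8 | [(2R,3R)-2-(2,2-dimethoxyethyl)-3-(iodomethyl)butane-1,4-diyl] diacetate | COC(OC)C[C@@H](COC(C)=O)[C@H](COC(C)=O)CI
F5 | step 8 | {(2R,3R)-4-acetoxy-2-(acetoxymethyl)-3-(2,2-dimethoxyethyl)butyl}zinc iodide | COC(OC)C[C@@H](COC(C)=O)[C@H](COC(C)=O)C[Zn]I
F6 | step 2 | lithium (4R)-4-benzyl-2-oxo-1,3-oxazolidin-3-ide | [Li+].O=C1[N-][C@H](Cc2ccccc2)CO1
F7 | step 2 | methyl (E)-4-[(4R)-4-benzyl-2-oxo-1,3-oxazolidin-3-yl]-4-oxobut-2-enoate | COC(=O)/C=C/C(=O)N1[C@H](Cc2ccccc2)COC1=O
F8 | step 2 | methyl (1R,2R)-2-{[(4R)-4-benzyl-2-oxo-1,3-oxazolidin-3-yl]carbonyl}cyclohex-4-ene-1-carboxylate | C1[C@@H](C(=O)N2[C@H](Cc3ccccc3)COC2=O)[C@H](C(=O)OC)CC=C1
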